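0.2545 M of target stands in the ash run at 6.6 h, out of 0.400 M of starting material charged, and it rose by just 0.006300 M over the last 2.00 h.

| setting | cedar | ash | maple |
|---|---|---|---|
| starting material | 0.400 M | 0.400 M | 0.400 M |
| partner | 1.00 M | 3.00 M | 1.00 M |
| time |  |  | 16 h |

| run | time / h | [target] / M |
|---|---|---|
| cedar run | 0.50 | 0.0086 |
| cedar run | 1.5 | 0.0468 |
| cedar run | 2.9 | 0.1088 |
| cedar run | 4.6 | 0.1630 |
| cedar run | 6.6 | 0.1918 |
| ash run | 0.50 | 0.0195 |
| ash run | 1.5 | 0.1041 |
| ash run | 2.9 | 0.1972 |
| ash run | 4.6 | 0.2482 |
| ash run | 6.6 | 0.2545 |

(scatter of a reading: 0.001 M)

1. reaction order in [partner] at the outset, round the charge of the cedar run, defined at two percent of the starting material turned into target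
2. target in the maple run at 16 h, as a share of the starting material charged

- Overall: starting material + partner -> target.
- Constant volume, constant temperature.
- "The second partner" is partner.
- An order is taken over about fifteen percent of the charge, up and down.

The maple flask repeats the cedar charge. So I turn the question round: what must be true for its target at 16 h to stand level with the cedar reading of 0.1918 M at 6.6 h?

I assume target leaks away at first order, like a tank with a lifetime. The amount lost is then the area under the target curve divided by that lifetime, and it cannot exceed the charge not standing as target. The ash run averages 0.176 M of target up to 6.6 h, with 0.146 M not standing as target at the end. The area under the curve over that missing amount, 7.96 h, is the balance lifetime: the shortest lifetime the balance allows.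

I hold the cedar curve level from 6.6 h to 16 h. Its average up to 6.6 h is 0.110 M, and the level strip adds to its area. A level maple target then needs a lifetime of at least 12.1 h, longer than the ash value.

I commit to the ash value, a floor, as an estimate. By this reckoning the cedar flask has made 0.283 M by 6.6 h, with 0.117 M of the charge to come. Its feed runs at 0.0367 M h⁻¹, so I let it fade with a time constant of 3.20 h. Integrating feed against leak gives my estimate for the maple flask at 16 h: 0.109 M, or 27.2 % of the charge.

The forecast differs, higher than my share, with 56 % and an order of 0.55; it says the cedar run “should plateau near 0.22 M, about 56%”.

The order round the cedar charge comes out at 0.54, and the maple flask gives a share of 36.1 %.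

    starting material + partner → intermediate (0.3362 M⁻¹ h⁻¹)
    intermediate → target (0.5472 h⁻¹)
    target → decomposed product (0.08892 h⁻¹)
    2 partner → lost reagent (0.04572 M⁻¹ h⁻¹)

The lifetime of target is 11.2 h, above the ash balance lifetime of 7.96 h and below the 12.1 h that a level maple target needs. In the maple flask, starting material and partner make intermediate, which passes on to target with a time constant of 1.83 h. Target decays to decomposed product meanwhile, and partner goes to lost reagent with a first half-life of 10.9 h by this step alone. At 16 h the maple flask holds 0.144 M of target, below the cedar reading of 0.1918 M.

The data stem from a simulated flask for an exercise.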